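**Retrosynthetic overview**

1. The strategy rests on ring C being a 2,4-dihydroxy-6-alkylphenyl ketone: C1' carries the acyl carbon bound to C4 of ring B, oxygen sits on C2' and C4', and the CH2 link to the pyranone sits on C6'. A [4+2] reaction of an acetoacetate-derived 1,3-dioxygenated diene with the C4 ynone builds exactly this ring, forming C1'–C2' and C5'–C6'.
2. The ynone comes from a tetralone-4-carboxylic acid (acid chloride plus alkynylstannane). Ring B is closed at C1–C8a by Friedel–Crafts acylation of a 2-aryl-3-benzyloxy-3-methylglutaric acid.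
3. C3 and C4 are set by Sharpless epoxidation of an (E)-2-methyl-3-arylallyl alcohol and anti opening at the benzylic carbon by a vinyl cuprate; the two vinyl groups later become the two carboxyl groups.
4. After ring C, the C6' CH2 is joined to C6 of a 4-benzyloxy-2-pyranone (ring D, from two molecules of malonyl dichloride) through a benzylic zinc reagent, and all benzyl groups are removed by hydrogenolysis.
5. Ring order: ring A is bought, ring B (step 10), ring C (step 15), ring D made apart (step 19) and attached (step 21).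

Key step: step 15

Remark on the chemistry: D-(−)-diethyl tartrate is taken to give the (2R,3R) epoxy alcohol 5, by analogy with the (2S,3S) epoxide that the L-(+) ester gives from (E)-2-methylcinnamyl alcohol. Compounds 1, 2, 15, 19 and 28 are taken as commercial. Tetralone atoms are numbered C1–C8a as in the target; ring C atoms are primed.

**Route**

Step 1
Reactants: 1 3,5-bis(benzyloxy)benzaldehyde; 2 ethyl 2-(triphenylphosphoranylidene)propanoate
Product: 3 ethyl (2E)-3-[3,5-bis(benzyloxy)phenyl]-2-methylprop-2-enoate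
Conditions: toluene, 90 °C
Reagents that add atoms: none
Why: Wittig olefination with a stabilised α-methyl ylide should give the trisubstituted enoate with the aryl group trans to the ester, the geometry that later places the C4 substituent cis to the C3 oxygen.

Step 2
Reactants: 3 ethyl (2E)-3-[3,5-bis(benzyloxy)phenyl]-2-methylprop-2-enoate
Product: 4 (2E)-3-[3,5-bis(benzyloxy)phenyl]-2-methylprop-2-en-1-ol
Conditions: iBu2AlH, CH2Cl2, −78 to 0 °C; aq. KNaC4H4O6 work-up
Reagents that add atoms: none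
Why: 1,2-reduction of the conjugated ester by the aluminium hydride should give the allylic alcohol needed for directed epoxidation without touching the benzyl ethers.

Step 3
Reactants: 4 (2E)-3-[3,5-bis(benzyloxy)phenyl]-2-methylprop-2-en-1-ol
Product: 5 [(2R,3R)-3-[3,5-bis(benzyloxy)phenyl]-2-methyloxiran-2-yl]methanol
Conditions: Ti(OiPr)4 (10 mol%), D-(−)-diethyl tartrate (12 mol%), t-BuOOH, 4 Å molecular sieves, CH2Cl2, −20 °C
Reagents that add atoms: tert-butyl hydroperoxide, CC(C)(C)OO
Why: Sharpless asymmetric epoxidation of an (E)-2-methyl-3-arylallyl alcohol should deliver oxygen to one alkene face under control of the titanium tartrate complex and so set both oxirane carbons (the later C3 and the benzylic carbon) as R.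

Step 4
Reactants: 5 [(2R,3R)-3-[3,5-bis(benzyloxy)phenyl]-2-methyloxiran-2-yl]methanol
Product: 6 (2S,3S)-3-[3,5-bis(benzyloxy)phenyl]-2-methylpent-4-ene-1,2-diol
Conditions: CH2=CHMgBr (4 equiv), CuI (20 mol%), THF, −40 to −10 °C
Reagents that add atoms: vinylmagnesium bromide, C=C[Mg]Br
Why: Copper-catalysed Grignard opening of a 3-aryl-2,3-epoxy alcohol should proceed by SN2 attack at the benzylic carbon (the other oxirane carbon is fully substituted) with inversion, which fixes the later C4 with the vinyl group, the future acyl carbon, on the side of the C3 oxygen once ring B is closed.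

Step 5
Reactants: 6 (2S,3S)-3-[3,5-bis(benzyloxy)phenyl]-2-methylpent-4-ene-1,2-diol
Product: 8 (2S)-2-{(1S)-1-[3,5-bis(benzyloxy)phenyl]prop-2-en-1-yl}-2-methyloxirane, via primary tosylate 7 (not isolated)
Conditions: NaH, 1-(4-methylbenzenesulfonyl)imidazole, THF, 0 °C to rt
Reagents that add atoms: none
Why: Selective sulfonylation of the primary alkoxide followed by intramolecular Williamson displacement by the tertiary alkoxide should give the terminal epoxide with both stereocentres untouched.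

Step 6
Reactants: 8 (2S)-2-{(1S)-1-[3,5-bis(benzyloxy)phenyl]prop-2-en-1-yl}-2-methyloxirane
Product: 9 (3S,4R)-3-[3,5-bis(benzyloxy)phenyl]-4-methylhepta-1,6-dien-4-ol
Conditions: CH2=CHMgBr, CuI (10 mol%), THF, −30 to 0 °C
Reagents that add atoms: vinylmagnesium bromide, C=C[Mg]Br
Why: Copper-catalysed Grignard opening of the 2,2-disubstituted oxirane at its CH2 carbon should add the allyl arm whose inner CH becomes C1, leaving the tertiary alcohol at C3.

Step 7
Reactants: 9 (3S,4R)-3-[3,5-bis(benzyloxy)phenyl]-4-methylhepta-1,6-dien-4-ol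
Product: 10 1,3-bis(benzyloxy)-5-[(3S,4R)-4-(benzyloxy)-4-methylhepta-1,6-dien-3-yl]benzene
Conditions: NaH, BnBr, Bu4NI (cat.), DMF, 0 °C to rt
Reagents that add atoms: benzyl bromide, BrCc1ccccc1
Why: Williamson benzylation of the tertiary alkoxide is placed here, before any carbonyl group exists, so that base-induced β-elimination cannot occur.

Step 8
Reactants: 10 1,3-bis(benzyloxy)-5-[(3S,4R)-4-(benzyloxy)-4-methylhepta-1,6-dien-3-yl]benzene
Product: 11 (2S,3R)-3-(benzyloxy)-2-[3,5-bis(benzyloxy)phenyl]-3-methylpentanedial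
Conditions: O3 (2.2 equiv, metered), CH2Cl2/MeOH, −78 °C; Me2S, −78 °C to rt; used crude
Reagents that add atoms: ozone, [O-][O+]=O
Why: Ozonolysis with reductive work-up should cleave both terminal alkenes, which react far faster than the alkoxy arene, under neutral conditions that keep the α-aryl aldehyde centre intact.

Step 9
Reactants: 11 (2S,3R)-3-(benzyloxy)-2-[3,5-bis(benzyloxy)phenyl]-3-methylpentanedial
Product: 12 (2S,3R)-3-(benzyloxy)-2-[3,5-bis(benzyloxy)phenyl]-3-methylpentanedioic acid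
Conditions: NaClO2, NaH2PO4, 2-methylbut-2-ene, t-BuOH/H2O, 0 °C to rt
Reagents that add atoms: sodium chlorite, [Na+].[O-]Cl=O
Why: Pinnick oxidation in weakly acidic buffer with a hypochlorite scavenger should convert both aldehydes into acids without epimerising the α-aryl centre or chlorinating the ring.

Step 10
Reactants: 12 (2S,3R)-3-(benzyloxy)-2-[3,5-bis(benzyloxy)phenyl]-3-methylpentanedioic acid
Product: 14 (1S,2R)-2,5,7-tris(benzyloxy)-2-methyl-4-oxo-1,2,3,4-tetrahydronaphthalene-1-carboxylic acid, via cyclic anhydride 13 (not isolated)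
Conditions: (CF3CO)2O, CH2Cl2, 0 °C; then CF3CO2H, 0 °C to rt; aqueous work-up
Reagents that add atoms: none
Why: Intramolecular Friedel–Crafts acylation, the classical closure of 2-arylglutaric anhydrides to 4-oxotetralin-1-carboxylic acids, should close ring B at C1–C8a because only the CH2-side carbonyl can reach an ortho carbon of the strongly activated, symmetrical 3,5-dialkoxyphenyl ring in a six-membered closure.

Step 11
Reactants: 15 tert-butyldimethyl(prop-2-yn-1-yloxy)silane
Product: 16 tributyl{3-[(tert-butyldimethylsilyl)oxy]prop-1-yn-1-yl}stannane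
Conditions: n-BuLi, THF, −78 °C; Bu3SnCl, −78 °C to rt
Reagents that add atoms: tributyltin chloride, CCCC[Sn](Cl)(CCCC)CCCC
Why: Deprotonation of the terminal alkyne and quenching of the lithium acetylide with the tin chloride is the standard preparation of alkynylstannanes.

Step 12
Reactants: 14 (1S,2R)-2,5,7-tris(benzyloxy)-2-methyl-4-oxo-1,2,3,4-tetrahydronaphthalene-1-carboxylic acid; 16 tributyl{3-[(tert-butyldimethylsilyl)oxy]prop-1-yn-1-yl}stannane
Product: 18 (3R,4S)-3,6,8-tris(benzyloxy)-4-{4-[(tert-butyldimethylsilyl)oxy]but-2-ynoyl}-3-methyl-3,4-dihydronaphthalen-1(2H)-one, via acid chloride 17 (not isolated)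
Conditions: 1-chloro-N,N,2-trimethylprop-1-en-1-amine, CH2Cl2, 0 °C to rt; then 16, Pd2(dba)3 (2.5 mol%), tri(2-furyl)phosphine (10 mol%), toluene, rt to 40 °C
Reagents that add atoms: none
Why: The chloroenamine makes the acid chloride without HCl or base, and Stille acylation (Pd-catalysed coupling of an acid chloride with an alkynylstannane) should then give the ynone under non-basic conditions that spare the epimerisable C4 and the β-benzyloxy ketone.

Step 13
Reactants: 19 methyl acetoacetate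
Product: 20 methyl 3-[(trimethylsilyl)oxy]but-2-enoate
Conditions: Me3SiCl, Et3N, hexane, rt
Reagents that add atoms: chlorotrimethylsilane, C[Si](C)(C)Cl
Why: O-silylation of the enol form of a β-keto ester with a silyl chloride and an amine base is standard.

Step 14
Reactants: 20 methyl 3-[(trimethylsilyl)oxy]but-2-enoate
Product: 21 (1Z)-1-methoxy-1,3-bis[(trimethylsilyl)oxy]buta-1,3-diene
Conditions: LiN(iPr)2, THF, −78 °C; Me3SiCl, −78 °C to rt; distilled, used fresh
Reagents that add atoms: chlorotrimethylsilane, C[Si](C)(C)Cl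
Why: γ-Deprotonation of the silyl enol ether and O-silylation of the resulting dienolate is the standard preparation of 1-alkoxy-1,3-bis(silyloxy)dienes.

Step 15
Reactants: 18 (3R,4S)-3,6,8-tris(benzyloxy)-4-{4-[(tert-butyldimethylsilyl)oxy]but-2-ynoyl}-3-methyl-3,4-dihydronaphthalen-1(2H)-one; 21 (1Z)-1-methoxy-1,3-bis[(trimethylsilyl)oxy]buta-1,3-diene
Product: 24 (3R,4S)-3,6,8-tris(benzyloxy)-4-[2-({[tert-butyl(dimethyl)silyl]oxy}methyl)-4,6-dihydroxybenzoyl]-3-methyl-3,4-dihydronaphthalen-1(2H)-one, via cyclohexadiene cycloadduct 22 (not isolated), via bis(trimethylsilyl) aryl ether 23 (not isolated)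
Conditions: 21 (3 equiv), toluene, 80 °C, sealed tube; then 10% aq. citric acid/THF, rt
Reagents that add atoms: none
Why: The electron-rich diene and the ynone should combine in a normal-demand Diels–Alder reaction in which the CH2 terminus of the diene bonds to the β-carbon of the ynone (future C6') and the ketene acetal carbon bonds to the α-carbon (future C1'), giving cyclohexa-1,4-diene 22. 1,4-Elimination of methanol aromatises 22 to the bis(silyl) ether 23, and mild acid hydrolysis frees the hydroxyls at C2' and C4'. The closest known reactions are cycloadditions of alkynyl ketones and esters with 1-alkoxy-1,3-bis(silyloxy)dienes that give resorcylate-type arenes. Ring C is closed by an intermolecular [4+2] cycloaddition that forms C1'–C2' and C5'–C6' in one operation, and no lasting stereocentre is created because the ketal carbon of 22 is lost on aromatisation. The step needs regioselectivity, which the matched polarisation secures (the carbonyl makes the CH2OSi-bearing alkyne carbon electrophilic and the two oxygen substituents make the diene CH2 terminus nucleophilic), and chemoselectivity for the alkyne over the deactivated C1 ketone. Thermal, base-free conditions are chosen because C4–H is acidic and the C3 benzyloxy group is β to both ketones.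

Step 16
Reactants: 24 (3R,4S)-3,6,8-tris(benzyloxy)-4-[2-({[tert-butyl(dimethyl)silyl]oxy}methyl)-4,6-dihydroxybenzoyl]-3-methyl-3,4-dihydronaphthalen-1(2H)-one
Product: 25 (3R,4S)-3,6,8-tris(benzyloxy)-4-[2,4-bis(benzyloxy)-6-({[tert-butyl(dimethyl)silyl]oxy}methyl)benzoyl]-3-methyl-3,4-dihydronaphthalen-1(2H)-one
Conditions: BnOH, PPh3, diisopropyl azodicarboxylate (3 equiv each), THF, 0 °C to rt
Reagents that add atoms: benzyl alcohol, OCc1ccccc1
Why: Mitsunobu etherification should benzylate both ring C phenols (the chelated C2' hydroxyl more slowly) under near-neutral conditions that do not enolise C4, and the protection is needed because free phenols would quench the benzylic zinc reagent of step 21.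

Step 17
Reactants: 25 (3R,4S)-3,6,8-tris(benzyloxy)-4-[2,4-bis(benzyloxy)-6-({[tert-butyl(dimethyl)silyl]oxy}methyl)benzoyl]-3-methyl-3,4-dihydronaphthalen-1(2H)-one
Product: 26 (3R,4S)-3,6,8-tris(benzyloxy)-4-[2,4-bis(benzyloxy)-6-(hydroxymethyl)benzoyl]-3-methyl-3,4-dihydronaphthalen-1(2H)-one
Conditions: HF·pyridine, THF/pyridine, 0 °C to rt
Reagents that add atoms: none
Why: Buffered fluoride desilylation should cleave the primary silyl ether while the benzyl ethers and the β-benzyloxy ketone stay intact, and the absence of acid and methanol keeps the ortho-acyl benzyl alcohol from being trapped as a cyclic ketal.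

Step 18
Reactants: 26 (3R,4S)-3,6,8-tris(benzyloxy)-4-[2,4-bis(benzyloxy)-6-(hydroxymethyl)benzoyl]-3-methyl-3,4-dihydronaphthalen-1(2H)-one
Product: 27 (3R,4S)-3,6,8-tris(benzyloxy)-4-[2,4-bis(benzyloxy)-6-(bromomethyl)benzoyl]-3-methyl-3,4-dihydronaphthalen-1(2H)-one
Conditions: CBr4, PPh3, CH2Cl2, 0 °C
Reagents that add atoms: carbon tetrabromide, BrC(Br)(Br)Br
Why: Appel bromination should convert the primary benzylic alcohol into the bromide under neutral conditions.

Step 19
Reactants: 28 malonyl dichloride (two molecules combine)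
Product: 31 6-chloro-4-hydroxy-2H-pyran-2-one, via chlorocarbonyl pyranone 29 (not isolated), via pyranone carboxylic acid 30 (not isolated)
Conditions: neat, rt to 45 °C; then H2O/dioxane, 60 °C
Reagents that add atoms: malonyl dichloride (second molecule of 28), ClC(=O)CC(Cl)=O; water, O
Why: Self-condensation of two molecules of malonyl dichloride (C-acylation of one by the other, then lactonisation through the enol oxygen of an acid chloride, with loss of two HCl) should give the chlorocarbonyl pyranone, and hydrolysis of its acid chloride by water followed by decarboxylation of the resulting β-keto-type acid is a known route to this chloropyranone, which forms ring D.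

Step 20
Reactants: 31 6-chloro-4-hydroxy-2H-pyran-2-one
Product: 32 4-(benzyloxy)-6-chloro-2H-pyran-2-one
Conditions: BnOH, PPh3, diisopropyl azodicarboxylate, THF, 0 °C to rt
Reagents that add atoms: benzyl alcohol, OCc1ccccc1
Why: Mitsunobu alkylation of the acidic 4-hydroxyl of a 4-hydroxy-2-pyranone should occur on oxygen and avoids free base that could displace the C6 chloride.

Step 21
Reactants: 27 (3R,4S)-3,6,8-tris(benzyloxy)-4-[2,4-bis(benzyloxy)-6-(bromomethyl)benzoyl]-3-methyl-3,4-dihydronaphthalen-1(2H)-one; 32 4-(benzyloxy)-6-chloro-2H-pyran-2-one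
Product: 34 (3R,4S)-3,6,8-tris(benzyloxy)-4-{2,4-bis(benzyloxy)-6-[(4-(benzyloxy)-2-oxo-2H-pyran-6-yl)methyl]benzoyl}-3-methyl-3,4-dihydronaphthalen-1(2H)-one, via benzylic zinc bromide 33 (not isolated)
Conditions: Zn dust, LiCl, THF, 0 °C; then 32, Pd(PPh3)4 (5 mol%), THF, rt to 45 °C
Reagents that add atoms: none
Why: Zinc should insert into the benzylic bromide in the presence of LiCl while the ketones survive, and Negishi coupling with the activated C6–Cl bond of the pyranone (oxidative addition to zerovalent palladium, transmetalation, reductive elimination) should form the C6'–CH2–C6 link under neutral conditions.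

Step 22
Reactants: 34 (3R,4S)-3,6,8-tris(benzyloxy)-4-{2,4-bis(benzyloxy)-6-[(4-(benzyloxy)-2-oxo-2H-pyran-6-yl)methyl]benzoyl}-3-methyl-3,4-dihydronaphthalen-1(2H)-one
Product: 35 (3R,4S)-4-{2,4-dihydroxy-6-[(4-hydroxy-2-oxo-2H-pyran-6-yl)methyl]benzoyl}-3,6,8-trihydroxy-3-methyl-3,4-dihydronaphthalen-1(2H)-one
Conditions: H2 (1 atm), Pd/C (10% Pd on carbon), EtOAc/MeOH, rt
Reagents that add atoms: none
Why: Hydrogenolysis should remove all six benzyl groups, including the tertiary one, under neutral conditions that leave the chelated aryl ketones, the pyranone and both stereocentres untouched.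

**Compound list**

1 | 3,5-bis(benzyloxy)benzaldehyde | O=Cc1cc(OCc2ccccc2)cc(OCc2ccccc2)c1 | starting material
2 | ethyl 2-(triphenylphosphoranylidene)propanoate | CCOC(=O)C(C)=P(c1ccccc1)(c1ccccc1)c1ccccc1 | starting material
3 | ethyl (2E)-3-[3,5-bis(benzyloxy)phenyl]-2-methylprop-2-enoate | CCOC(=O)/C(C)=C/c1cc(OCc2ccccc2)cc(OCc2ccccc2)c1 | intermediate
4 | (2E)-3-[3,5-bis(benzyloxy)phenyl]-2-methylprop-2-en-1-ol | OC/C(C)=C/c1cc(OCc2ccccc2)cc(OCc2ccccc2)c1 | intermediate
5 | [(2R,3R)-3-[3,5-bis(benzyloxy)phenyl]-2-methyloxiran-2-yl]methanol | C[C@]1(CO)O[C@@H]1c1cc(OCc2ccccc2)cc(OCc2ccccc2)c1 | intermediate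
6 | (2S,3S)-3-[3,5-bis(benzyloxy)phenyl]-2-methylpent-4-ene-1,2-diol | C[C@@](O)(CO)[C@H](c1cc(OCc2ccccc2)cc(OCc2ccccc2)c1)C=C | intermediate
7 | (2S,3S)-3-[3,5-bis(benzyloxy)phenyl]-2-hydroxy-2-methylpent-4-en-1-yl 4-methylbenzenesulfonate | C[C@@](O)(COS(=O)(=O)c1ccc(C)cc1)[C@H](c1cc(OCc2ccccc2)cc(OCc2ccccc2)c1)C=C | intermediate
8 | (2S)-2-{(1S)-1-[3,5-bis(benzyloxy)phenyl]prop-2-en-1-yl}-2-methyloxirane | C[C@@]1(CO1)[C@H](c2cc(OCc3ccccc3)cc(OCc3ccccc3)c2)C=C | intermediate
9 | (3S,4R)-3-[3,5-bis(benzyloxy)phenyl]-4-methylhepta-1,6-dien-4-ol | C[C@@](O)(CC=C)[C@H](c1cc(OCc2ccccc2)cc(OCc2ccccc2)c1)C=C | intermediate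
10 | 1,3-bis(benzyloxy)-5-[(3S,4R)-4-(benzyloxy)-4-methylhepta-1,6-dien-3-yl]benzene | C[C@@](OCc1ccccc1)(CC=C)[C@H](c1cc(OCc2ccccc2)cc(OCc2ccccc2)c1)C=C | intermediate
11 | (2S,3R)-3-(benzyloxy)-2-[3,5-bis(benzyloxy)phenyl]-3-methylpentanedial | C[C@@](OCc1ccccc1)(CC=O)[C@H](c1cc(OCc2ccccc2)cc(OCc2ccccc2)c1)C=O | intermediate
12 | (2S,3R)-3-(benzyloxy)-2-[3,5-bis(benzyloxy)phenyl]-3-methylpentanedioic acid | C[C@@](OCc1ccccc1)(CC(=O)O)[C@H](c1cc(OCc2ccccc2)cc(OCc2ccccc2)c1)C(=O)O | intermediate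
13 | (3S,4R)-4-(benzyloxy)-3-[3,5-bis(benzyloxy)phenyl]-4-methyloxane-2,6-dione | C[C@@]1(OCc2ccccc2)CC(=O)OC(=O)[C@H]1c1cc(OCc2ccccc2)cc(OCc2ccccc2)c1 | intermediate
14 | (1S,2R)-2,5,7-tris(benzyloxy)-2-methyl-4-oxo-1,2,3,4-tetrahydronaphthalene-1-carboxylic acid | C[C@@]1(OCc2ccccc2)CC(=O)c2c(OCc3ccccc3)cc(OCc3ccccc3)cc2[C@@H]1C(=O)O | intermediate
15 | tert-butyldimethyl(prop-2-yn-1-yloxy)silane | C#CCO[Si](C)(C)C(C)(C)C | starting material
16 | tributyl{3-[(tert-butyldimethylsilyl)oxy]prop-1-yn-1-yl}stannane | CCCC[Sn](CCCC)(CCCC)C#CCO[Si](C)(C)C(C)(C)C | intermediate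
17 | (1S,2R)-2,5,7-tris(benzyloxy)-2-methyl-4-oxo-1,2,3,4-tetrahydronaphthalene-1-carbonyl chloride | C[C@@]1(OCc2ccccc2)CC(=O)c2c(OCc3ccccc3)cc(OCc3ccccc3)cc2[C@@H]1C(Cl)=O | intermediate
18 | (3R,4S)-3,6,8-tris(benzyloxy)-4-{4-[(tert-butyldimethylsilyl)oxy]but-2-ynoyl}-3-methyl-3,4-dihydronaphthalen-1(2H)-one | C[C@@]1(OCc2ccccc2)CC(=O)c2c(OCc3ccccc3)cc(OCc3ccccc3)cc2[C@@H]1C(=O)C#CCO[Si](C)(C)C(C)(C)C | intermediate
19 | methyl acetoacetate | COC(=O)CC(C)=O | starting material
20 | methyl 3-[(trimethylsilyl)oxy]but-2-enoate (E/Z mixture, geometry lost in step 14) | COC(=O)C=C(C)O[Si](C)(C)C | intermediate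
21 | (1Z)-1-methoxy-1,3-bis[(trimethylsilyl)oxy]buta-1,3-diene | CO/C(O[Si](C)(C)C)=C/C(=C)O[Si](C)(C)C | intermediate
22 | (3R,4S)-3,6,8-tris(benzyloxy)-4-{[2-({[tert-butyl(dimethyl)silyl]oxy}methyl)-6-methoxy-4,6-bis(trimethylsilyloxy)cyclohexa-1,4-dien-1-yl]carbonyl}-3-methyl-3,4-dihydronaphthalen-1(2H)-one (ketal carbon epimeric) | C[C@@]1(OCc2ccccc2)CC(=O)c2c(OCc3ccccc3)cc(OCc3ccccc3)cc2[C@@H]1C(=O)C1=C(CO[Si](C)(C)C(C)(C)C)CC(O[Si](C)(C)C)=CC1(OC)O[Si](C)(C)C | intermediate
23 | (3R,4S)-3,6,8-tris(benzyloxy)-4-[2-({[tert-butyl(dimethyl)silyl]oxy}methyl)-4,6-bis(trimethylsilyloxy)benzoyl]-3-methyl-3,4-dihydronaphthalen-1(2H)-one | C[C@@]1(OCc2ccccc2)CC(=O)c2c(OCc3ccccc3)cc(OCc3ccccc3)cc2[C@@H]1C(=O)c1c(O[Si](C)(C)C)cc(O[Si](C)(C)C)cc1CO[Si](C)(C)C(C)(C)C | intermediate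
24 | (3R,4S)-3,6,8-tris(benzyloxy)-4-[2-({[tert-butyl(dimethyl)silyl]oxy}methyl)-4,6-dihydroxybenzoyl]-3-methyl-3,4-dihydronaphthalen-1(2H)-one | C[C@@]1(OCc2ccccc2)CC(=O)c2c(OCc3ccccc3)cc(OCc3ccccc3)cc2[C@@H]1C(=O)c1c(O)cc(O)cc1CO[Si](C)(C)C(C)(C)C | intermediate
25 | (3R,4S)-3,6,8-tris(benzyloxy)-4-[2,4-bis(benzyloxy)-6-({[tert-butyl(dimethyl)silyl]oxy}methyl)benzoyl]-3-methyl-3,4-dihydronaphthalen-1(2H)-one | C[C@@]1(OCc2ccccc2)CC(=O)c2c(OCc3ccccc3)cc(OCc3ccccc3)cc2[C@@H]1C(=O)c1c(OCc2ccccc2)cc(OCc2ccccc2)cc1CO[Si](C)(C)C(C)(C)C | intermediate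
26 | (3R,4S)-3,6,8-tris(benzyloxy)-4-[2,4-bis(benzyloxy)-6-(hydroxymethyl)benzoyl]-3-methyl-3,4-dihydronaphthalen-1(2H)-one | C[C@@]1(OCc2ccccc2)CC(=O)c2c(OCc3ccccc3)cc(OCc3ccccc3)cc2[C@@H]1C(=O)c1c(OCc2ccccc2)cc(OCc2ccccc2)cc1CO | intermediate
27 | (3R,4S)-3,6,8-tris(benzyloxy)-4-[2,4-bis(benzyloxy)-6-(bromomethyl)benzoyl]-3-methyl-3,4-dihydronaphthalen-1(2H)-one | C[C@@]1(OCc2ccccc2)CC(=O)c2c(OCc3ccccc3)cc(OCc3ccccc3)cc2[C@@H]1C(=O)c1c(OCc2ccccc2)cc(OCc2ccccc2)cc1CBr | intermediate
28 | malonyl dichloride | ClC(=O)CC(Cl)=O | starting material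
29 | 6-chloro-4-hydroxy-2-oxo-2H-pyran-3-carbonyl chloride | O=C(Cl)c1c(O)cc(Cl)oc1=O | intermediate
30 | 6-chloro-4-hydroxy-2-oxo-2H-pyran-3-carboxylic acid | O=C(O)c1c(O)cc(Cl)oc1=O | intermediate
31 | 6-chloro-4-hydroxy-2H-pyran-2-one | O=c1cc(O)cc(Cl)o1 | intermediate
32 | 4-(benzyloxy)-6-chloro-2H-pyran-2-one | O=c1cc(OCc2ccccc2)cc(Cl)o1 | intermediate
33 | [3,5-bis(benzyloxy)-2-{[(1S,2R)-2,5,7-tris(benzyloxy)-2-methyl-4-oxo-1,2,3,4-tetrahydronaphthalen-1-yl]carbonyl}benzyl]zinc bromide | C[C@@]1(OCc2ccccc2)CC(=O)c2c(OCc3ccccc3)cc(OCc3ccccc3)cc2[C@@H]1C(=O)c1c(OCc2ccccc2)cc(OCc2ccccc2)cc1C[Zn]Br | intermediate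
34 | (3R,4S)-3,6,8-tris(benzyloxy)-4-{2,4-bis(benzyloxy)-6-[(4-(benzyloxy)-2-oxo-2H-pyran-6-yl)methyl]benzoyl}-3-methyl-3,4-dihydronaphthalen-1(2H)-one | C[C@@]1(OCc2ccccc2)CC(=O)c2c(OCc3ccccc3)cc(OCc3ccccc3)cc2[C@@H]1C(=O)c1c(OCc2ccccc2)cc(OCc2ccccc2)cc1Cc1cc(OCc2ccccc2)cc(=O)o1 | intermediate
35 | (3R,4S)-4-{2,4-dihydroxy-6-[(4-hydroxy-2-oxo-2H-pyran-6-yl)methyl]benzoyl}-3,6,8-trihydroxy-3-methyl-3,4-dihydronaphthalen-1(2H)-one | C[C@@]1(O)CC(=O)c2c(O)cc(O)cc2[C@@H]1C(=O)c1c(O)cc(O)cc1Cc1cc(O)cc(=O)o1 | target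

**Counts**

Total step count: 22. Longest linear sequence: 17 steps (steps 1 to 10, 12, 15 to 18, 21, 22).

**Steps most likely to fail**

Step 15 (key step). The cycloaddition to the hindered internal alkyne may be slow, so that desilylation or silyl transfer of the acyclic diene, conjugate addition without ring closure, or thermal loss of benzyl alcohol from C3 with aromatisation of ring B outruns ring C formation. Fallback: setting out from 18, the acyclic diene is replaced by the cyclic, s-cis-locked 5,5-dimethyl-1,3-bis(trimethylsilyloxy)cyclohexa-1,3-diene F1, made from dimedone by double O-silylation (Me3SiCl/Et3N, then LiN(iPr)2/Me3SiCl). Heating 18 with F1 in toluene at 120–140 °C should give the bicyclo[2.2.2]octadiene adduct (3R,4S)-3,6,8-tris(benzyloxy)-4-{[3-({[tert-butyl(dimethyl)silyl]oxy}methyl)-8,8-dimethyl-1,5-bis(trimethylsilyloxy)bicyclo[2.2.2]octa-2,5-dien-2-yl]carbonyl}-3-methyl-3,4-dihydronaphthalen-1(2H)-one F2 with the same orientation (unsubstituted diene terminus to the ynone β-carbon). F2 should lose 2-methylpropene by retro-[4+2] reaction and so come back to the route at 23, which citric acid hydrolysis converts into 24.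

Step 21. Wurtz-type homocoupling or protonation may consume the benzylic zinc reagent during insertion next to the ortho ketone, or oxidative addition at the chloropyranone may be too slow to keep up with its decay. Fallback: the polarity is inverted so that no organometallic is made on the large fragment. Setting out from 32, Pd(PPh3)4-catalysed stannylation with Bu3SnSnBu3 (toluene, 100 °C) should give 4-(benzyloxy)-6-(tributylstannyl)-2H-pyran-2-one F3. Stille coupling of F3 with bromide 27 (Pd2(dba)3, tri(2-furyl)phosphine, THF, 50 °C), a neutral coupling in which the benzylic bromide is the electrophile, comes back to the route at 34.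

Step 10. Acid may ionise the tertiary C3 benzyloxy group or, once the ketone exists, drive β-elimination and aromatisation of ring B to a naphthol; alternatively the anhydride may be too weakly activated to acylate. Fallback: an acid-free closure setting out from 10. Bromination with N-bromosuccinimide (MeCN, 0 °C), expected para to one benzyloxy group and ortho to the side chain, should give 1,5-bis(benzyloxy)-2-bromo-3-[(3S,4R)-4-(benzyloxy)-4-methylhepta-1,6-dien-3-yl]benzene F4. A 6-exo Heck cyclisation onto the allyl group (Pd(OAc)2, P(o-tolyl)3, Et3N, MeCN, 80 °C) should close ring B as (1S,2R)-2,5,7-tris(benzyloxy)-1-ethenyl-2-methyl-4-methylidene-1,2,3,4-tetrahydronaphthalene F5. Ozonolysis of both alkenes (O3, CH2Cl2/MeOH, −78 °C; Me2S) should give (1S,2R)-2,5,7-tris(benzyloxy)-2-methyl-4-oxo-1,2,3,4-tetrahydronaphthalene-1-carbaldehyde F6, and Pinnick oxidation as in step 9 comes back to the route at 14.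

**Further compounds**

F1 | step 15 | 5,5-dimethyl-1,3-bis(trimethylsilyloxy)cyclohexa-1,3-diene | CC1(C)CC(O[Si](C)(C)C)=CC(O[Si](C)(C)C)=C1
F2 | step 15 | (3R,4S)-3,6,8-tris(benzyloxy)-4-{[3-({[tert-butyl(dimethyl)silyl]oxy}methyl)-8,8-dimethyl-1,5-bis(trimethylsilyloxy)bicyclo[2.2.2]octa-2,5-dien-2-yl]carbonyl}-3-methyl-3,4-dihydronaphthalen-1(2H)-one (bridgehead epimers) | C[C@@]1(OCc2ccccc2)CC(=O)c2c(OCc3ccccc3)cc(OCc3ccccc3)cc2[C@@H]1C(=O)C1=C(CO[Si](C)(C)C(C)(C)C)C2C(O[Si](C)(C)C)=CC1(O[Si](C)(C)C)CC2(C)C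
F3 | step 21 | 4-(benzyloxy)-6-(tributylstannyl)-2H-pyran-2-one | CCCC[Sn](CCCC)(CCCC)c1cc(OCc2ccccc2)cc(=O)o1
F4 | step 10 | 1,5-bis(benzyloxy)-2-bromo-3-[(3S,4R)-4-(benzyloxy)-4-methylhepta-1,6-dien-3-yl]benzene | C[C@@](OCc1ccccc1)(CC=C)[C@H](c1cc(OCc2ccccc2)cc(OCc2ccccc2)c1Br)C=C
F5 | step 10 | (1S,2R)-2,5,7-tris(benzyloxy)-1-ethenyl-2-methyl-4-methylidene-1,2,3,4-tetrahydronaphthalene | C[C@@]1(OCc2ccccc2)CC(=C)c2c(OCc3ccccc3)cc(OCc3ccccc3)cc2[C@@H]1C=C
F6 | step 10 | (1S,2R)-2,5,7-tris(benzyloxy)-2-methyl-4-oxo-1,2,3,4-tetrahydronaphthalene-1-carbaldehyde | C[C@@]1(OCc2ccccc2)CC(=O)c2c(OCc3ccccc3)cc(OCc3ccccc3)cc2[C@@H]1C=O
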